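**Retrosynthetic overview**
- Last cut: the depsidone ester C(=O)–O (seven-membered ring), giving a diaryl-ether seco acid that is closed by base-free carbodiimide lactonisation.
- Next cut: the diaryl ether C–O, giving ring A as an 8-bromoisocoumarin (its enol lactone masks both the acid and the 2-oxoheptyl ketone) and the C5 phenol of the ring B spiroketal lactone; joined by Ullmann coupling.
- Ring B: the aryl–CH2 bond and both C–O bonds of the spiro acyl ketal are cut together, giving 2,4,5-trihydroxybenzoic acid and a δ-hydroxy β-keto sulfoxonium ylide made from (R)-δ-hexalactone. One operation builds the oxane and the isochromanone lactone and sets the spiro centre by anomeric equilibration.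
- Ring A: the same C–H acylmethylation logic, with the hexanoyl ylide on 2-bromo-4-methoxybenzoic acid.
- Ring order: oxane + isochromanone lactone (one pot), then the ring A pyranone (temporary, opened again), then the dioxepinone.

Assumption: (R)-δ-hexalactone (≥98% ee), 2,4,5-trihydroxybenzoic acid and 2-bromo-4-methoxybenzoic acid are bought as catalogue chemicals.

**Step 1**
Reactants: 1 (R)-δ-hexalactone [(6R)-6-methyloxan-2-one]; 2 trimethylsulfoxonium iodide
Product: 3 (6R)-1-[dimethyl(oxo)-λ6-sulfanylidene]-6-hydroxyheptan-2-one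
Conditions: Me3S(O)I (2.0 equiv), KOtBu (2.0 equiv), THF, reflux, 2 h; then 1, 0 °C to rt, 3 h
Reagents that add atoms: none
Why: Corey–Chaykovsky-type acylation of dimethylsulfoxonium methylide by the lactone carbonyl opens the ring to the stabilised β-keto sulfoxonium ylide, the liberated alkoxide taking up the acidic α-proton, and the carbinol stereocentre is a spectator.

**Step 2**
Reactants: 4 2,4,5-trihydroxybenzoic acid; 3 (6R)-1-[dimethyl(oxo)-λ6-sulfanylidene]-6-hydroxyheptan-2-one
Product: 6 (3S,6'R)-5,6,8-trihydroxy-6'-methylspiro[isochromane-3,2'-oxan]-1-one, via hydroxy keto acid 5 (not isolated)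
Conditions: [Cp*Rh(MeCN)3](SbF6)2 (5 mol %; Cp* = C5Me5), NaOAc (30 mol %), 3 (1.3 equiv), HFIP, 60 °C, Ar, 12 h; then TsOH·H2O (20 mol %), 40 °C, 2 h
Reagents that add atoms: none
Why: Proposed new method: carboxylate-assisted ortho C–H metalation of 4 by the cationic trivalent rhodium catalyst can occur only at C6 (the other ortho position carries OH), the ylide then binds and loses DMSO to give a rhodium carbene that inserts into the Rh–aryl bond and is protonated off to hydroxy keto acid 5, whose secondary alcohol closes the oxane hemiketal and whose carboxyl group closes the acyl ketal lactone under acid, equilibration placing the methyl group equatorial and the lactone oxygen axial (anomeric control) so that the 6'R centre from 1 fixes the spiro centre as 3S; the closest known chemistry is the trivalent rhodium or divalent ruthenium-catalysed annulation of benzoic acids with α-keto sulfoxonium ylides to 3-substituted isocoumarins, combined with acid-catalysed spiroketalisation of hydroxy keto acids.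

**Step 3**
Reactants: 6 (3S,6'R)-5,6,8-trihydroxy-6'-methylspiro[isochromane-3,2'-oxan]-1-one
Product: 7 (3S,6'R)-5,8-dihydroxy-6-(methoxymethoxy)-6'-methylspiro[isochromane-3,2'-oxan]-1-one
Conditions: MOMCl (1.05 equiv), iPr2NEt (1.1 equiv), CH2Cl2, −20 to 0 °C, Ar
Reagents that add atoms: chloromethyl methyl ether (MOMCl), COCCl
Why: Williamson-type acetal protection is selective for the C6 hydroxyl, the most acidic (para to the lactone carbonyl) and least hindered phenol, while the C8 hydroxyl is hydrogen-bonded to the carbonyl and the C5 hydroxyl is flanked by C4H2 and O6.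

**Step 4**
Reactants: 8 hexanoyl chloride; 2 trimethylsulfoxonium iodide
Product: 9 1-[dimethyl(oxo)-λ6-sulfanylidene]heptan-2-one
Conditions: Me3S(O)I (3.0 equiv), KOtBu (3.0 equiv), THF, reflux, 2 h; then 8, 0 °C to rt
Reagents that add atoms: none
Why: Acylation of dimethylsulfoxonium methylide by the acid chloride (Corey–Chaykovsky ylide acylation), a second equivalent of methylide deprotonating the β-keto sulfoxonium salt to the stable ylide.

**Step 5**
Reactants: 10 2-bromo-4-methoxybenzoic acid; 9 1-[dimethyl(oxo)-λ6-sulfanylidene]heptan-2-one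
Product: 12 8-bromo-6-methoxy-3-pentyl-1H-isochromen-1-one, via keto acid 11 (not isolated)
Conditions: [Cp*Rh(MeCN)3](SbF6)2 (5 mol %), NaOAc (30 mol %), 9 (1.3 equiv), HFIP, 80 °C, 16 h
Reagents that add atoms: none
Why: Known carboxylate-directed C–H acylmethylation/cyclodehydration of a benzoic acid with a sulfoxonium ylide under trivalent rhodium catalysis; C6 is the only free ortho position, the aryl bromide is inert to this catalyst, and the isocoumarin formed masks both the acid and the benzylic ketone for the coupling.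

**Step 6**
Reactants: 7 (3S,6'R)-5,8-dihydroxy-6-(methoxymethoxy)-6'-methylspiro[isochromane-3,2'-oxan]-1-one; 12 8-bromo-6-methoxy-3-pentyl-1H-isochromen-1-one
Product: 13 8-{[(3S,6'R)-8-hydroxy-6-(methoxymethoxy)-6'-methyl-1-oxospiro[isochromane-3,2'-oxan]-5-yl]oxy}-6-methoxy-3-pentyl-1H-isochromen-1-one
Conditions: CuI (10 mol %), picolinic acid (20 mol %), K3PO4 (2.5 equiv), DMSO, 90 °C, Ar, 24 h
Reagents that add atoms: none
Why: Ullmann diaryl ether synthesis with the copper/picolinic acid system for hindered partners; the C–Br bond is activated by the peri lactone carbonyl and the C5 phenoxide is the only free non-chelated phenol (O6 is blocked as MOM, O8 is hydrogen-bonded to its carbonyl), so the ether forms at O5.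

**Step 7**
Reactants: 13 8-{[(3S,6'R)-8-hydroxy-6-(methoxymethoxy)-6'-methyl-1-oxospiro[isochromane-3,2'-oxan]-5-yl]oxy}-6-methoxy-3-pentyl-1H-isochromen-1-one
Product: 15 2-{[(3S,6'R)-6,8-dihydroxy-6'-methyl-1-oxospiro[isochromane-3,2'-oxan]-5-yl]oxy}-4-methoxy-6-(2-oxoheptyl)benzoic acid, via MOM keto acid 14 (not isolated)
Conditions: KOH (6 equiv), 1,4-dioxane/H2O (2:1), 50 °C, 3 h; then 3 M HCl to pH 1, 40 °C, 4 h
Reagents that add atoms: water (delivered as KOH/H2O), O
Why: Saponification of the enol lactone releases the ring A carboxylic acid and the 2-oxoheptyl ketone, and the acidic work-up hydrolyses the MOM acetal and re-closes the ring B spiro acyl ketal if hydroxide has opened it, under the same thermodynamic control so the 3S centre is retained.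

**Step 8**
Reactants: 15 2-{[(3S,6'R)-6,8-dihydroxy-6'-methyl-1-oxospiro[isochromane-3,2'-oxan]-5-yl]oxy}-4-methoxy-6-(2-oxoheptyl)benzoic acid
Product: 16 CNP0301127.1 (target depsidone)
Conditions: DCC (1.3 equiv), CH2Cl2 (0.005 M), 0 °C to rt, 16 h
Reagents that add atoms: none
Why: Base-free carbodiimide lactonisation: the O-acylisourea of the ring A acid is captured by the adjacent C6 phenol across the diaryl ether to close the seven-membered depsidone ring, the C8 phenol being chelated and out of reach, and the absence of base keeps the benzylic ketone from enolising onto the activated acid.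

**Compound list**
1 | (R)-δ-hexalactone, (6R)-6-methyloxan-2-one | C[C@@H]1CCCC(=O)O1 | starting material
2 | trimethylsulfoxonium iodide | C[S+](C)(C)=O.[I-] | starting material
3 | (6R)-1-[dimethyl(oxo)-λ6-sulfanylidene]-6-hydroxyheptan-2-one | CS(C)(=O)=CC(=O)CCC[C@@H](C)O | intermediate
4 | 2,4,5-trihydroxybenzoic acid | OC(=O)c1cc(O)c(O)cc1O | starting material
5 | 3,4,6-trihydroxy-2-[(6R)-6-hydroxy-2-oxoheptyl]benzoic acid (not isolated) | C[C@@H](O)CCCC(=O)Cc1c(O)c(O)cc(O)c1C(=O)O | intermediate
6 | (3S,6'R)-5,6,8-trihydroxy-6'-methylspiro[isochromane-3,2'-oxan]-1-one | Oc1cc(O)c2c(c1O)C[C@]1(CCC[C@@H](C)O1)OC2=O | intermediate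
7 | (3S,6'R)-5,8-dihydroxy-6-(methoxymethoxy)-6'-methylspiro[isochromane-3,2'-oxan]-1-one | COCOc1cc(O)c2c(c1O)C[C@]1(CCC[C@@H](C)O1)OC2=O | intermediate
8 | hexanoyl chloride | CCCCCC(=O)Cl | starting material
9 | 1-[dimethyl(oxo)-λ6-sulfanylidene]heptan-2-one | CCCCCC(=O)C=S(C)(C)=O | intermediate
10 | 2-bromo-4-methoxybenzoic acid | COc1ccc(C(=O)O)c(Br)c1 | starting material
11 | 2-bromo-4-methoxy-6-(2-oxoheptyl)benzoic acid (not isolated) | CCCCCC(=O)Cc1cc(OC)cc(Br)c1C(=O)O | intermediate
12 | 8-bromo-6-methoxy-3-pentyl-1H-isochromen-1-one | CCCCCC1=Cc2cc(OC)cc(Br)c2C(=O)O1 | intermediate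
13 | 8-{[(3S,6'R)-8-hydroxy-6-(methoxymethoxy)-6'-methyl-1-oxospiro[isochromane-3,2'-oxan]-5-yl]oxy}-6-methoxy-3-pentyl-1H-isochromen-1-one | CCCCCC1=Cc2cc(OC)cc(Oc3c(OCOC)cc(O)c4c3C[C@]3(CCC[C@@H](C)O3)OC4=O)c2C(=O)O1 | intermediate
14 | 2-{[(3S,6'R)-8-hydroxy-6-(methoxymethoxy)-6'-methyl-1-oxospiro[isochromane-3,2'-oxan]-5-yl]oxy}-4-methoxy-6-(2-oxoheptyl)benzoic acid (not isolated) | CCCCCC(=O)Cc1cc(OC)cc(Oc2c(OCOC)cc(O)c3c2C[C@]2(CCC[C@@H](C)O2)OC3=O)c1C(=O)O | intermediate
15 | 2-{[(3S,6'R)-6,8-dihydroxy-6'-methyl-1-oxospiro[isochromane-3,2'-oxan]-5-yl]oxy}-4-methoxy-6-(2-oxoheptyl)benzoic acid | CCCCCC(=O)Cc1cc(OC)cc(Oc2c(O)cc(O)c3c2C[C@]2(CCC[C@@H](C)O2)OC3=O)c1C(=O)O | intermediate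
16 | CNP0301127.1: depsidone (dibenzo[b,e][1,4]dioxepin-11-one core) with methoxy and 2-oxoheptyl on ring A; ring B carries a free hydroxyl and is fused to the (3S,6'R)-6'-methylspiro[isochromane-3,2'-oxan]-1-one acyl ketal, with the ether oxygen at its C5 and the ester oxygen at its C6 | CCCCCC(=O)Cc1cc(OC)cc2c1C(=O)Oc1cc(O)c3c(c1O2)C[C@]1(CCC[C@@H](C)O1)OC3=O | target

**Step count**
Total steps: 8. Longest linear sequence: 6 (steps 1, 2, 3, 6, 7, 8).

**Three steps most likely to fail**

Step 2. The free hydroxyl of ylide 3 or the carboxylate may be alkylated by the ylide (O–H insertion) in competition with C–H insertion. The hydroxyquinol-type acid 4 is also oxidation-sensitive, and spirocyclisation may stop at the isocoumarin stage. The fallback sets out from 3 and comes back at 6. The hydroxyl of 3 is silylated (TBSCl, imidazole, DMF) to (6R)-6-[(tert-butyldimethylsilyl)oxy]-1-[dimethyl(oxo)-λ6-sulfanylidene]heptan-2-one F1. F1 is annulated with 4 under the rhodium conditions of step 5, and the product is isolated as the isocoumarin 5,6,8-trihydroxy-3-[(4R)-4-[(tert-butyldimethylsilyl)oxy]pentyl]-1H-isochromen-1-one F2. TsOH·H2O in wet THF at 40 °C then removes the silyl group, and the freed alcohol adds across the enol lactone double bond under the same anomeric control to give 6.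

Step 6. Both partners are hindered (a 2,6-disubstituted phenoxide and a peri-substituted bromide). The chelated C8 phenoxide could compete, the hydroquinone-like 5,8-diol of 7 is sensitive to oxidation, and the isocoumarin may be opened by base. The fallback sets out from 7 and 10 and comes back at 13, reversing the order of events. A classical ortho-carboxylate-assisted Ullmann condensation of 7 with the unhindered acid 10 (CuI, K2CO3, DMF, 110 °C) gives 2-{[(3S,6'R)-8-hydroxy-6-(methoxymethoxy)-6'-methyl-1-oxospiro[isochromane-3,2'-oxan]-5-yl]oxy}-4-methoxybenzoic acid F3. Its ring A carboxyl group then directs the rhodium-catalysed acylmethylation/cyclodehydration with ylide 9 at the only free ortho C–H, and this delivers 13.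

Step 8. The activated ring A acid can be trapped by its own ketone (as the enol) to re-form the isocoumarin, the diaryl-ether isomer of the target, instead of lactonising. The product aryl ester is also base-sensitive. The fallback sets out from 15 and comes back at 16, keeping the ketone masked through the lactonisation. 1,2-Bis(trimethylsilyloxy)ethane with catalytic TMSOTf (CH2Cl2, −78 to −20 °C, aqueous citric acid work-up) converts 15 into 2-{[(3S,6'R)-6,8-dihydroxy-6'-methyl-1-oxospiro[isochromane-3,2'-oxan]-5-yl]oxy}-4-methoxy-6-[(2-pentyl-1,3-dioxolan-2-yl)methyl]benzoic acid F4. DCC in dilute CH2Cl2 closes the seven-membered ring to the dioxolane-protected depsidone (the 1,3-dioxolane ketal of 16 at the heptan-2-one carbonyl) F5. Pyridinium p-toluenesulfonate in wet acetone at 40 °C then releases the ketone to give 16.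

**Further compounds**
F1 | step 2 | (6R)-6-[(tert-butyldimethylsilyl)oxy]-1-[dimethyl(oxo)-λ6-sulfanylidene]heptan-2-one | CS(C)(=O)=CC(=O)CCC[C@@H](C)O[Si](C)(C)C(C)(C)C
F2 | step 2 | 5,6,8-trihydroxy-3-[(4R)-4-[(tert-butyldimethylsilyl)oxy]pentyl]-1H-isochromen-1-one | CC(C)(C)[Si](C)(C)O[C@H](C)CCCC1=Cc2c(O)c(O)cc(O)c2C(=O)O1
F3 | step 6 | 2-{[(3S,6'R)-8-hydroxy-6-(methoxymethoxy)-6'-methyl-1-oxospiro[isochromane-3,2'-oxan]-5-yl]oxy}-4-methoxybenzoic acid | COc1ccc(C(=O)O)c(Oc2c(OCOC)cc(O)c3c2C[C@]2(CCC[C@@H](C)O2)OC3=O)c1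
F4 | step 8 | 2-{[(3S,6'R)-6,8-dihydroxy-6'-methyl-1-oxospiro[isochromane-3,2'-oxan]-5-yl]oxy}-4-methoxy-6-[(2-pentyl-1,3-dioxolan-2-yl)methyl]benzoic acid | CCCCCC1(Cc2cc(OC)cc(Oc3c(O)cc(O)c4c3C[C@]3(CCC[C@@H](C)O3)OC4=O)c2C(=O)O)OCCO1
F5 | step 8 | 1,3-dioxolane ketal of target 16 at the heptan-2-one carbonyl | CCCCCC1(Cc2cc(OC)cc3c2C(=O)Oc2cc(O)c4c(c2O3)C[C@]2(CCC[C@@H](C)O2)OC4=O)OCCO1
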